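The constants stand at 30 °C, and my first step is to carry them to 50 °C: the unfolding of free enzyme gains a factor 1200, far more than the factor 3.4 gained by the making of product.

    free enzyme → unfolded enzyme (k1 = 1.3 × 10⁻⁶ s⁻¹, Ea1 = 289 kJ mol⁻¹)
    substrate + free enzyme → product + free enzyme, rate k2*[substrate]*[free enzyme]/(1 + ([substrate]/Km2) + ([substrate]/Ksi2)^2) (Km2 = 0.072 M, Ksi2 = 44 mM, k2 = 120 L mol⁻¹ s⁻¹, Ea2 = 50.0 kJ mol⁻¹)
    substrate + product ⇌ idle adduct, settled at all times (K3 = 14 L mol⁻¹, ΔH3 = 50.0 kJ mol⁻¹)
    (constants at 30 °C)

| flask | substrate | free enzyme | time | remark | temperature |
|---|---|---|---|---|---|
| maple | 0.050 M | 0.01 mol% | 40 min | at 30 °C until 12 min, from then on at 50 °C |  |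
| birch | 0.050 M | 0.01 mol% | 40 min |  | 50 °C |
| ash | 0.050 M | 0.01 mol% | 40 min |  | 30 °C |

* the flask that comes out highest in amount of product, in percent of the substrate charged, or "all alike" when all lie within 1.5 percentage points (maple / birch / ash / all alike)
* product at the end, in percent of the substrate charged, maple
* product at the end, in percent of the substrate charged, birch
* product at the end, in percent of the substrate charged, ash

- in percentages every species weighs as the substrate in it: one idle adduct counts as two
- for product the idle adduct is counted in
- the constants hold at 30 °C; other temperatures follow from the activation energies and enthalpies
- in an amount of product, one idle adduct counts as one product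

I write the balance of free enzyme, charged at 0.01 mol% of the substrate. Its one way out is unfolding, a first-order loss, so its mean life is the inverse of the rate constant. The making of product runs as the rate constant times c(free enzyme) times an effective substrate level, which rises with c(substrate) and is then pushed back by it (substrate inhibition). That level tops out at c(substrate) = 44 mM, with the value 16.9 mM, and the charge of 0.050 M starts close to the top, at 16.7 mM.

Now the ladder. First on the ladder is the idle adduct, kept at balance from the first moment; it sets no clock of its own and draws c(substrate) down. Next comes the mean life of free enzyme at 50 °C, 10.6 min. Then comes the clearing time at 50 °C, the time to turn over the whole charge at the top rate with the enzyme intact: 24.1 min. The run of 40 min is longer. The clearing time at 30 °C is longer again, 82.4 min, and the mean life at 30 °C, 214 h, stands far above both. So hot enzyme unfolds before it can clear the charge, and cold enzyme outlasts the run, but the run ends before the clearing time is up.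

Mean life over clearing time at 50 °C gives 44.0%. This is the reach: the most product, as a share of the charge, that this loading can make at that temperature before it has unfolded.

Birch gets 97.7% of its reach in the run, a ceiling of 43.0%. Ash has the ceiling 48.5%, run time over clearing time. Maple can bank up to 14.6% cold and add its reach over the remaining 28.0 min, a ceiling of 55.4%. I commit to maple, then ash, then birch, each landing below its ceiling as c(substrate) falls away from the top.

The forecast gives 49.5% for maple, 40.5% for birch and 46% for ash, hence maple, holding that “maple gains from a stable 12-minute start followed by a fast finish”.

The simulation gives 49.6% in maple, 40.5% in birch and 46.2% in ash, so maple stands highest, and each flask lies under my ceiling. Birch has half of its turnover up to 40 min behind it by 6.61 min, before the half-life of its free enzyme, 7.4 min, has passed, and left for 400 min it reaches 41.3%, still less than the reach. The neighbour of birch with 0.017 mol% of free enzyme has a reach of 74.8%, and it gives 59.9% at 40.0 min, with 20.4% of the substrate still unbound.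

All constants are invented; the rest is arithmetic.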